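**Retrosynthetic overview**
Feature: in ring B (the pyranone), quaternary C2 lies between ring oxygen O1 and the C3 methylene, and C3 is alpha to the C4 ketone on ring A (the benzene). C2 is therefore an aryl sec-alkyl ether carbon whose single hydrogen has been exchanged for C3.
Key disconnection C2–C3: a rhodium carbenoid at C3, made from the aryl diazomethyl ketone, inserts with retention into the O1-activated tertiary C2–H. Ring A is bought and ring B is the only ring formed.
Disconnection O1–C2: Mitsunobu inversion of (S)-sulcatol on the 2-OH of 5-O-MOM 4-bromo-2,5-dihydroxybenzaldehyde sets the (R)-methine. The sequence CHO → CO2H → COCl → COCHN2 supplies C4 and C3.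
The side-chain alkene stands in, free of O–H, for the tertiary alcohol during the carbenoid step. Markovnikov hydration and MOM removal follow ring closure.

Key step: step 6

Assumption: (S)-sulcatol is taken as purchasable in enantiopure form, and its optical purity sets that of the target because every later step only transfers this stereocentre.
Locants: chromanone numbering (O1, C2, C3, C4, C4a, C5–C8, C8a; side chain C1'–C4') is also used for the open-chain precursors.

**Step 1**
Reactants: 1 4-bromo-2,5-dimethoxybenzaldehyde
Product: 2 4-bromo-2,5-dihydroxybenzaldehyde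
Conditions: BBr3 (3 equiv), CH2Cl2, −78 °C → rt; H2O quench
Reagents that add atoms: none
Why: Lewis-acid aryl methyl ether cleavage, in which BBr3 complexes each ether oxygen and bromide removes the methyl group by SN2, should free both phenols while the aryl bromide and the aldehyde stay untouched.

**Step 2**
Reactants: 2 4-bromo-2,5-dihydroxybenzaldehyde
Product: 3 4-bromo-2-hydroxy-5-(methoxymethoxy)benzaldehyde
Conditions: MOMCl (1.05 equiv), i-Pr2NEt (1.2 equiv), CH2Cl2, 0 °C
Reagents that add atoms: chloromethyl methyl ether (MOMCl), COCCl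
Why: Chemoselective O-alkylation (acetal protection) should cap only the free 5-OH, the later C6–OH, because the 2-OH is tied up in a hydrogen bond to the formyl oxygen and is much less nucleophilic under amine base.

**Step 3**
Reactants: 3 4-bromo-2-hydroxy-5-(methoxymethoxy)benzaldehyde; 4 (S)-6-methylhept-5-en-2-ol ((S)-sulcatol)
Product: 5 4-bromo-5-(methoxymethoxy)-2-{[(2R)-6-methylhept-5-en-2-yl]oxy}benzaldehyde
Conditions: PPh3 (1.3 equiv), DIAD (1.3 equiv), THF, 0 °C → rt
Reagents that add atoms: none
Why: In this Mitsunobu etherification the acidic salicylaldehyde-type phenol protonates the betaine and its phenoxide displaces the oxyphosphonium of the unhindered secondary alcohol by SN2, so the (S)-carbinol is inverted to the (R)-ether methine that later becomes C2.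

**Step 4**
Reactants: 5 4-bromo-5-(methoxymethoxy)-2-{[(2R)-6-methylhept-5-en-2-yl]oxy}benzaldehyde
Product: 6 4-bromo-5-(methoxymethoxy)-2-{[(2R)-6-methylhept-5-en-2-yl]oxy}benzoic acid
Conditions: NaClO2, NaH2PO4, 2-methylbut-2-ene (30 equiv), t-BuOH/H2O, 0 °C → rt
Reagents that add atoms: NaClO2 (sodium chlorite), [Na+].[O-]Cl=O
Why: In the Pinnick oxidation chlorous acid adds to the aldehyde and fragments to the acid, the large excess of scavenger alkene intercepts HOCl before it reaches the side-chain alkene or ring A, and the phosphate buffer is too weakly acidic to harm the MOM acetal.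

**Step 5**
Reactants: 6 4-bromo-5-(methoxymethoxy)-2-{[(2R)-6-methylhept-5-en-2-yl]oxy}benzoic acid; 7 (trimethylsilyl)diazomethane
Product: 10 1-[4-bromo-5-(methoxymethoxy)-2-{[(2R)-6-methylhept-5-en-2-yl]oxy}phenyl]-2-diazoethan-1-one, via acid chloride 8 (not isolated), via C-silyl diazoketone 9 (not isolated)
Conditions: Me2C=C(Cl)NMe2 (1.1 equiv), CH2Cl2, 0 °C → rt, concentrate; 7 (1.5 equiv), Et3N (1.2 equiv), THF/MeCN 1:1, 0 °C → rt; sat aq NaHCO3
Reagents that add atoms: (trimethylsilyl)diazomethane 7, C[Si](C)(C)C=[N+]=[N-] (C3 and N2 of 10, also Si of 9); 1-chloro-N,N,2-trimethylprop-1-en-1-amine, CC(C)=C(Cl)N(C)C (Cl of 8)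
Why: Neutral acid chloride formation with the alpha-chloroenamine (an amide is the only by-product, so neither the MOM acetal nor the alkene meets HCl) followed by Arndt–Eistert-type C-acylation of the diazoalkane, with Et3N taking up HCl and the labile C–Si bond of 9 hydrolysing on aqueous work-up, should give the terminal diazoketone without touching the ether stereocentre.

**Step 6**
Reactants: 10 1-[4-bromo-5-(methoxymethoxy)-2-{[(2R)-6-methylhept-5-en-2-yl]oxy}phenyl]-2-diazoethan-1-one
Product: 11 (2R)-7-bromo-6-(methoxymethoxy)-2-methyl-2-(4-methylpent-3-en-1-yl)-2,3-dihydro-4H-chromen-4-one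
Conditions: Rh2(OAc)4 (1 mol %), dry CH2Cl2 (final about 5 mM), reflux, 10 added by syringe pump over 4 h, Ar
Reagents that add atoms: none
Why: Rh2(OAc)4 binds the diazo carbon of 10, N2 departs, and the electrophilic rhodium carbenoid at C3 engages the C2–H sigma bond in a concerted, asynchronous three-centre transition state in which hydrogen moves to C3 while C2–C3 forms and the catalyst is released. The closest known reaction type is the dirhodium-carboxylate-catalysed intramolecular C–H insertion of 2-alkoxyaryl diazoketones next to the ether oxygen, which gives chroman-4-ones, combined with the well-established retention seen when diazocarbonyl carbenoids insert into stereogenic tertiary C–H bonds. Ring B closes by 1,6-insertion, C3 bonding to C2 across the rigid tether C4–C4a–C8a–O1 through a six-membered transition state; the five-membered alternative has no C–H (that position is O1) and the CH3 and C1' hydrogens would demand seven-membered rings. The C2 stereocentre is controlled only by the (R)-methine set in step 3: C3 arrives on the face that the hydrogen leaves, so configuration is retained and the descriptor remains R (O1 > C3 > C1' > CH3). The selectivity needed is insertion over capture of the carbenoid by the O1 lone pair (five-membered oxonium ylide, then 1,2-shift or loss of the sec-alkyl group) and over attack on the side-chain alkene; it is secured by the weak donor character of O1 (conjugated through ring A with the ortho acyl group), by the reversibility of ylide formation on rhodium together with the poor migratory aptitude of a sec-alkyl group, by the tertiary, oxygen-activated nature of C2–H, and by the nine- or ten-membered ring that cyclopropanation would require. Slow addition into dilute, dry catalyst solution holds down carbenoid dimerisation, O–H insertion of water and intermolecular attack on the alkene or the OCH2O group, and the side chain deliberately carries no hydroxyl.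

**Step 7**
Reactants: 11 (2R)-7-bromo-6-(methoxymethoxy)-2-methyl-2-(4-methylpent-3-en-1-yl)-2,3-dihydro-4H-chromen-4-one
Product: 12 (2R)-7-bromo-2-(4-hydroxy-4-methylpentyl)-6-(methoxymethoxy)-2-methyl-2,3-dihydro-4H-chromen-4-one
Conditions: Co(acac)2 (20 mol %), PhSiH3 (3 equiv), O2 (1 atm), THF, rt
Reagents that add atoms: dioxygen, O=O
Why: In the Mukaiyama hydration a cobalt hydride delivers a hydrogen atom to the less substituted alkene carbon, O2 traps the tertiary radical and the silane reduces the peroxide, which should give the Markovnikov tertiary alcohol under neutral conditions that spare the aryl bromide, the ketone, the C2 ether and the MOM group (kept on so that no oxidisable free para-alkoxyphenol meets cobalt and O2), with no new stereocentre formed.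

**Step 8**
Reactants: 12 (2R)-7-bromo-2-(4-hydroxy-4-methylpentyl)-6-(methoxymethoxy)-2-methyl-2,3-dihydro-4H-chromen-4-one
Product: 13 (2R)-7-bromo-6-hydroxy-2-(4-hydroxy-4-methylpentyl)-2-methyl-2,3-dihydro-4H-chromen-4-one (CNP0351288.2)
Conditions: 3 M aq HCl, THF, 40 °C
Reagents that add atoms: none
Why: Acid-catalysed acetal hydrolysis of the aryl MOM ether, whose ortho-bromophenol is a good leaving group, should proceed at an acid strength too low to dehydrate the tertiary alcohol or to open ring B by retro-oxa-Michael reaction, so C2 stays (R), and base is avoided for the same reason.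

**Compound list**
1 | 4-bromo-2,5-dimethoxybenzaldehyde | COc1cc(Br)c(OC)cc1C=O | starting material
2 | 4-bromo-2,5-dihydroxybenzaldehyde | Oc1cc(Br)c(O)cc1C=O | intermediate
3 | 4-bromo-2-hydroxy-5-(methoxymethoxy)benzaldehyde | COCOc1cc(C=O)c(O)cc1Br | intermediate
4 | (S)-6-methylhept-5-en-2-ol, (S)-sulcatol | CC(C)=CCC[C@H](C)O | starting material
5 | 4-bromo-5-(methoxymethoxy)-2-{[(2R)-6-methylhept-5-en-2-yl]oxy}benzaldehyde | CC(C)=CCC[C@@H](C)Oc1cc(Br)c(OCOC)cc1C=O | intermediate
6 | 4-bromo-5-(methoxymethoxy)-2-{[(2R)-6-methylhept-5-en-2-yl]oxy}benzoic acid | CC(C)=CCC[C@@H](C)Oc1cc(Br)c(OCOC)cc1C(=O)O | intermediate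
7 | (trimethylsilyl)diazomethane | C[Si](C)(C)C=[N+]=[N-] | starting material
8 | 4-bromo-5-(methoxymethoxy)-2-{[(2R)-6-methylhept-5-en-2-yl]oxy}benzoyl chloride (not isolated) | CC(C)=CCC[C@@H](C)Oc1cc(Br)c(OCOC)cc1C(=O)Cl | intermediate
9 | 1-[4-bromo-5-(methoxymethoxy)-2-{[(2R)-6-methylhept-5-en-2-yl]oxy}phenyl]-2-diazo-2-(trimethylsilyl)ethan-1-one (not isolated) | CC(C)=CCC[C@@H](C)Oc1cc(Br)c(OCOC)cc1C(=O)C(=[N+]=[N-])[Si](C)(C)C | intermediate
10 | 1-[4-bromo-5-(methoxymethoxy)-2-{[(2R)-6-methylhept-5-en-2-yl]oxy}phenyl]-2-diazoethan-1-one | CC(C)=CCC[C@@H](C)Oc1cc(Br)c(OCOC)cc1C(=O)C=[N+]=[N-] | intermediate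
11 | (2R)-7-bromo-6-(methoxymethoxy)-2-methyl-2-(4-methylpent-3-en-1-yl)-2,3-dihydro-4H-chromen-4-one | CC(C)=CCC[C@]1(C)CC(=O)c2cc(OCOC)c(Br)cc2O1 | intermediate
12 | (2R)-7-bromo-2-(4-hydroxy-4-methylpentyl)-6-(methoxymethoxy)-2-methyl-2,3-dihydro-4H-chromen-4-one | CC(C)(O)CCC[C@]1(C)CC(=O)c2cc(OCOC)c(Br)cc2O1 | intermediate
13 | (2R)-7-bromo-6-hydroxy-2-(4-hydroxy-4-methylpentyl)-2-methyl-2,3-dihydro-4H-chromen-4-one | CC(C)(O)CCC[C@]1(C)CC(=O)c2cc(O)c(Br)cc2O1 | target

**Total step count:** 8. **Longest linear sequence:** 8 steps (1 → 13); 4 and 7 are bought and enter at steps 3 and 5.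

**Steps most likely to fail**

(a) Step 6. The carbenoid may be captured by the O1 lone pair faster than by the C2–H bond, after which the five-membered oxonium ylide sheds or shifts its sec-alkyl group. Carbenoid dimerisation and attack on the side-chain alkene are lesser drains.

The fallback gives up the C–H insertion, builds ring B by condensation and obtains the stereocentre by resolution. It sets out from 3 and comes back at 11.
- Addition of MeMgBr (2.2 equiv, THF, 0 °C) to 3 should give 5-bromo-2-(1-hydroxyethyl)-4-(methoxymethoxy)phenol F1.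
- MnO2 in CH2Cl2 should oxidise the benzylic alcohol to 1-[4-bromo-2-hydroxy-5-(methoxymethoxy)phenyl]ethan-1-one F2.
- A Kabbe condensation of F2 with 6-methylhept-5-en-2-one (CC(=O)CCC=C(C)C; pyrrolidine, MeOH, reflux; enamine aldol, dehydration, oxa-Michael closure) should give racemic 7-bromo-6-(methoxymethoxy)-2-methyl-2-(4-methylpent-3-en-1-yl)-2,3-dihydro-4H-chromen-4-one F3.
- Preparative chromatography on a polysaccharide chiral stationary phase should then deliver the (2R)-enantiomer 11, and steps 7 and 8 follow unchanged.

(b) Step 5. Acylation of the bulky, weakly nucleophilic diazoalkane by a hindered, electron-rich aroyl chloride may be sluggish. Traces of acid may also trigger cyclisation of the diazoketone onto O1 with loss of the sec-alkyl group.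

The fallback installs the diazo group by diazo transfer onto a methyl ketone. It sets out from 5 (step 4 is bypassed as well) and comes back at 10.
- MeMgBr (THF, −78 → 0 °C) should give 1-[4-bromo-5-(methoxymethoxy)-2-{[(2R)-6-methylhept-5-en-2-yl]oxy}phenyl]ethan-1-ol F4 as both carbinol epimers.
- MnO2 in CH2Cl2 should give 1-[4-bromo-5-(methoxymethoxy)-2-{[(2R)-6-methylhept-5-en-2-yl]oxy}phenyl]ethan-1-one F5.
- LiN(SiMe3)2 then CF3CO2CH2CF3 (THF, −78 °C) should give 1-[4-bromo-5-(methoxymethoxy)-2-{[(2R)-6-methylhept-5-en-2-yl]oxy}phenyl]-4,4,4-trifluorobutane-1,3-dione F6.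
- Detrifluoroacetylative diazo transfer (MsN3, Et3N, H2O, MeCN, rt) should give 10.

(c) Step 3. Coupling may be slow because the phenol is hydrogen-bonded and flanked by the formyl group. The activated alcohol may also eliminate, or inversion may be incomplete.

The fallback replaces in-situ redox activation by a preformed sulfonate and a fully formed phenoxide. It sets out from 4 and comes back at 5.
- MsCl and Et3N (CH2Cl2, 0 °C) should give (2S)-6-methylhept-5-en-2-yl methanesulfonate F7.
- The phenoxide of 3 (Cs2CO3, DMF, 50 °C) should displace the sulfonate by SN2 with inversion to give 5.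

**Further compounds**
F1 | step 6 | 5-bromo-2-(1-hydroxyethyl)-4-(methoxymethoxy)phenol | CC(O)c1cc(OCOC)c(Br)cc1O
F2 | step 6 | 1-[4-bromo-2-hydroxy-5-(methoxymethoxy)phenyl]ethan-1-one | CC(=O)c1cc(OCOC)c(Br)cc1O
F3 | step 6 | racemic 7-bromo-6-(methoxymethoxy)-2-methyl-2-(4-methylpent-3-en-1-yl)-2,3-dihydro-4H-chromen-4-one | CC(C)=CCCC1(C)CC(=O)c2cc(OCOC)c(Br)cc2O1
F4 | step 5 | 1-[4-bromo-5-(methoxymethoxy)-2-{[(2R)-6-methylhept-5-en-2-yl]oxy}phenyl]ethan-1-ol (both carbinol epimers) | CC(C)=CCC[C@@H](C)Oc1cc(Br)c(OCOC)cc1C(C)O
F5 | step 5 | 1-[4-bromo-5-(methoxymethoxy)-2-{[(2R)-6-methylhept-5-en-2-yl]oxy}phenyl]ethan-1-one | CC(C)=CCC[C@@H](C)Oc1cc(Br)c(OCOC)cc1C(C)=O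
F6 | step 5 | 1-[4-bromo-5-(methoxymethoxy)-2-{[(2R)-6-methylhept-5-en-2-yl]oxy}phenyl]-4,4,4-trifluorobutane-1,3-dione | CC(C)=CCC[C@@H](C)Oc1cc(Br)c(OCOC)cc1C(=O)CC(=O)C(F)(F)F
F7 | step 3 | (2S)-6-methylhept-5-en-2-yl methanesulfonate | CC(C)=CCC[C@H](C)OS(C)(=O)=O
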